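## Retrosynthetic overview

1. Last operations: face-selective epoxidation of the 1(10)-alkene, preceded by acylation of the 8-OH with (2R,3S)-2,3-dimethyloxirane-2-carboxylic acid, itself made from (S)-lactic acid by dioxolanone aldol, mesylation and base-induced ring closure.
2. Key disconnection C6–C7: an electroreductive, chromium-catalysed intramolecular 2-(methoxycarbonyl)allylation of a Z-enal by a (Z)-2-(bromomethyl)enoate closes the ten-membered ring, relays C8 to C7/C6 and leads straight to the α-methylene-γ-lactone.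
3. Acyclic precursor: allylic bromide from Baylis–Hillman reaction/bromination at C7; the Z-enal with its C3 benzoate from a 4-methylbutenolide (reduction, protection, oxidation).
4. Backbone C7–C4: (S)-glycidol + acetylide, zirconium-catalysed carboalumination/iodination (E-C1=C10), alkenyl-copper opening of methyl (S)-glycidate, Bestmann butenolide annulation.
5. Ring order: butenolide (temporary, fixes 4Z) → ten-membered carbocycle and γ-lactone (one step) → 1,10-oxirane; the side-chain oxirane is made separately.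

Assumption: (S)-glycidol, methyl (S)-glycidate and (S)-lactic acid are taken as inexpensive commercial enantiopure materials; germacrane numbering (C1–C15) is used for the ring carbons; TBS = tert-butyldimethylsilyl, TES = triethylsilyl, Bz = benzoyl.

## Route

Step 1
Reactants: 1 (S)-glycidol
Product: 2 (R)-pent-4-yne-1,2-diol
Conditions: LiC≡CH·H2NCH2CH2NH2 (3 equiv), DMSO, 0 °C → rt; aq. NH4Cl
Reagents that add atoms: lithium acetylide–ethylenediamine complex, [Li]C#C.NCCN
Why: SN2 epoxide opening by acetylide at the unsubstituted carbon (the Payne shift of glycidol alkoxide is degenerate and non-racemising), so the purchased C8 stereocentre is untouched.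

Step 2
Reactants: 2 (R)-pent-4-yne-1,2-diol
Product: 4 (R)-2-(TBS-oxy)-1-(TES-oxy)pent-4-yne, via mono-triethylsilyl ether 3 (not isolated)
Conditions: Et3SiCl (1.05 equiv), imidazole, CH2Cl2, −78 °C; then t-BuMe2SiOTf, 2,6-lutidine, −78 → 0 °C
Reagents that add atoms: chlorotriethylsilane, CC[Si](Cl)(CC)CC; tert-butyldimethylsilyl triflate, CC(C)(C)[Si](C)(C)OS(=O)(=O)C(F)(F)F
Why: Sequential selective silylation puts the labile TES group on the primary OH (later oxidised directly) and the robust TBS group on the secondary C8-OH.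

Step 3
Reactants: 4 (R)-2-(TBS-oxy)-1-(TES-oxy)pent-4-yne
Product: 6 (1E,4R)-4-(TBS-oxy)-1-iodo-2-methyl-5-(TES-oxy)pent-1-ene, via alkenylalane 5 (not isolated)
Conditions: Me3Al (3 equiv), Cp2ZrCl2 (0.25 equiv), CH2Cl2, 0 °C → rt; then I2, THF, −30 → 0 °C
Reagents that add atoms: trimethylaluminium, C[Al](C)C; iodine, II
Why: Negishi zirconium-catalysed carboalumination adds Me–Al syn across the terminal alkyne with methyl on the internal carbon, and iodinolysis with retention fixes the E-trisubstituted C1=C10 alkene.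

Step 4
Reactants: 6 (1E,4R)-4-(TBS-oxy)-1-iodo-2-methyl-5-(TES-oxy)pent-1-ene; 7 methyl (S)-glycidate
Product: 10 methyl (2S,4E,7R)-7-(TBS-oxy)-2-hydroxy-5-methyl-8-(TES-oxy)oct-4-enoate, via alkenyllithium 8 (not isolated), via alkenylmagnesium bromide 9 (not isolated)
Conditions: t-BuLi (2.05 equiv), Et2O, −78 °C; MgBr2·OEt2, −78 → −40 °C; CuI (10 mol%), then 7 (1.3 equiv), THF, −40 → −20 °C; aq. NH4Cl
Reagents that add atoms: none
Why: Iodine–lithium exchange with retention, transmetalation and copper-catalysed SN2 opening of the glycidate at its CH2 carbon join the two purchased stereocentres (C8, C3) without touching either.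

Step 5
Reactants: 10 methyl (2S,4E,7R)-7-(TBS-oxy)-2-hydroxy-5-methyl-8-(TES-oxy)oct-4-enoate
Product: 12 (3S,5E,8R)-8-(TBS-oxy)-3-hydroxy-6-methyl-9-(TES-oxy)non-5-en-2-one, via Weinreb amide 11 (not isolated)
Conditions: MeNH(OMe)·HCl (1.5 equiv), i-PrMgCl (4 equiv), THF, −20 °C; then MeMgBr (3 equiv), −20 → 0 °C; aq. NH4Cl
Reagents that add atoms: methylmagnesium bromide, C[Mg]Br
Why: One-pot Weinreb amide formation and Grignard addition stops at the methyl ketone through the chelated tetrahedral intermediate, the magnesium alkoxide protecting C3 from epimerisation.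

Step 6
Reactants: 12 (3S,5E,8R)-8-(TBS-oxy)-3-hydroxy-6-methyl-9-(TES-oxy)non-5-en-2-one
Product: 14 (5S)-5-[(2E,5R)-5-(TBS-oxy)-3-methyl-6-(TES-oxy)hex-2-enyl]-4-methylfuran-2(5H)-one, via phosphorane ester 13 (not isolated)
Conditions: Ph3P=C=C=O (1.3 equiv), toluene, 90 °C
Reagents that add atoms: (triphenylphosphoranylidene)ketene, O=C=C=P(c1ccccc1)(c1ccccc1)c1ccccc1
Why: Bestmann butenolide synthesis (O-acylation by the ketenylidene phosphorane, then intramolecular Wittig olefination of the ketone), the ring enforcing the cis (4Z) relationship of C3 and C6.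

Step 7
Reactants: 14 (5S)-5-[(2E,5R)-5-(TBS-oxy)-3-methyl-6-(TES-oxy)hex-2-enyl]-4-methylfuran-2(5H)-one
Product: 15 (2Z,4S,6E,9R)-9-(TBS-oxy)-3,7-dimethyl-10-(TES-oxy)deca-2,6-diene-1,4-diol
Conditions: i-Bu2AlH (3.5 equiv), CH2Cl2, −78 → 0 °C; Rochelle salt
Reagents that add atoms: none
Why: 1,2-Reduction of the butenolide through the lactol to the Z-ene-1,4-diol keeps the ring-derived alkene geometry.

Step 8
Reactants: 15 (2Z,4S,6E,9R)-9-(TBS-oxy)-3,7-dimethyl-10-(TES-oxy)deca-2,6-diene-1,4-diol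
Product: 17 (2Z,4S,6E,9R)-1,9-bis(TBS-oxy)-3,7-dimethyl-10-(TES-oxy)deca-2,6-dien-4-yl benzoate, via primary silyl ether 16 (not isolated)
Conditions: t-BuMe2SiCl (1.05 equiv), imidazole, CH2Cl2, −20 °C; then BzCl, pyridine, DMAP (cat.), 0 °C → rt
Reagents that add atoms: tert-butyldimethylsilyl chloride, CC(C)(C)[Si](C)(C)Cl; benzoyl chloride, O=C(Cl)c1ccccc1
Why: Steric differentiation (silylation of the primary allylic OH, then acylation of the secondary OH) installs the C3 benzoate of the target and blocks lactol formation later.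

Step 9
Reactants: 17 (2Z,4S,6E,9R)-1,9-bis(TBS-oxy)-3,7-dimethyl-10-(TES-oxy)deca-2,6-dien-4-yl benzoate
Product: 19 (2Z,4S,6E,9R)-1,9-bis(TBS-oxy)-3,7-dimethyl-10-oxodeca-2,6-dien-4-yl benzoate, via alkoxysulfonium chloride 18 (not isolated)
Conditions: (COCl)2, DMSO, CH2Cl2, −78 → −35 °C; then Et3N, −78 → 0 °C
Reagents that add atoms: none
Why: Under Swern conditions a primary TES ether is cleaved and oxidised directly to the aldehyde while TBS ethers and the benzoate persist.

Step 10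
Reactants: 19 (2Z,4S,6E,9R)-1,9-bis(TBS-oxy)-3,7-dimethyl-10-oxodeca-2,6-dien-4-yl benzoate
Product: 20 methyl (4R,6E,9S,10Z)-9-(benzoyloxy)-4,12-bis(TBS-oxy)-3-hydroxy-6,10-dimethyl-2-methylidenedodeca-6,10-dienoate (both C3 epimers)
Conditions: methyl acrylate (10 equiv), DABCO (1 equiv), MeOH (2 equiv), neat, rt, 3–5 d
Reagents that add atoms: methyl acrylate, C=CC(=O)OC
Why: Morita–Baylis–Hillman reaction of the activated α-silyloxy aldehyde; the new carbinol centre is irrelevant because it is removed in the next step.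

Step 11
Reactants: 20 methyl (4R,6E,9S,10Z)-9-(benzoyloxy)-4,12-bis(TBS-oxy)-3-hydroxy-6,10-dimethyl-2-methylidenedodeca-6,10-dienoate
Product: 21 methyl (2Z,4R,6E,9S,10Z)-9-(benzoyloxy)-2-(bromomethyl)-4,12-bis(TBS-oxy)-6,10-dimethyldodeca-2,6,10-trienoate
Conditions: NBS, Me2S, CH2Cl2, 0 °C, then 20, 0 °C → rt
Reagents that add atoms: N-bromosuccinimide, O=C1CCC(=O)N1Br
Why: Corey–Kim-type bromination of the Baylis–Hillman alcohol with allylic transposition (SN2') gives the thermodynamically preferred (Z)-2-(bromomethyl)enoate and consumes all electrophilic bromine before the other alkenes can react.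

Step 12
Reactants: 21 methyl (2Z,4R,6E,9S,10Z)-9-(benzoyloxy)-2-(bromomethyl)-4,12-bis(TBS-oxy)-6,10-dimethyldodeca-2,6,10-trienoate
Product: 22 methyl (2Z,4R,6E,9S,10Z)-9-(benzoyloxy)-2-(bromomethyl)-4-(TBS-oxy)-12-hydroxy-6,10-dimethyldodeca-2,6,10-trienoate
Conditions: CSA (10 mol%), MeOH/CH2Cl2 1:1, 0 °C
Reagents that add atoms: none
Why: Acid-catalysed methanolysis removes the unhindered primary allylic TBS ether much faster than the hindered secondary one, under conditions that contain no nucleophile for the allylic bromide.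

Step 13
Reactants: 22 methyl (2Z,4R,6E,9S,10Z)-9-(benzoyloxy)-2-(bromomethyl)-4-(TBS-oxy)-12-hydroxy-6,10-dimethyldodeca-2,6,10-trienoate
Product: 23 methyl (2Z,4R,6E,9S,10Z)-9-(benzoyloxy)-2-(bromomethyl)-4-(TBS-oxy)-6,10-dimethyl-12-oxododeca-2,6,10-trienoate
Conditions: Dess–Martin periodinane, NaHCO3, CH2Cl2, 0 °C → rt
Reagents that add atoms: none
Why: Buffered Dess–Martin oxidation gives the Z-enal without Z/E isomerisation or benzoate migration.

Step 14
Reactants: 23 methyl (2Z,4R,6E,9S,10Z)-9-(benzoyloxy)-2-(bromomethyl)-4-(TBS-oxy)-6,10-dimethyl-12-oxododeca-2,6,10-trienoate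
Product: 26 (3S,6R,7S,8R)-3-(benzoyloxy)-8-(TBS-oxy)germacra-1(10)E,4Z,11(13)-trien-12,6-olide, via trimethylsilyl ether 24 (not isolated), via hydroxy ester 25 (not isolated)
Conditions: CrCl2 (20 mol%), Me3SiCl (2.5 equiv), LiCl (0.3 M), DMF/THF 4:1, 20 °C, undivided cell, sacrificial Al anode, Ni-foam cathode, −1.0 V vs Ag/AgCl (ca. 2.2 F per mol), 23 added by syringe pump over 12 h (final 2 mM); then 0.5 M HCl, THF, 0 °C; p-TsOH·H2O (cat.), CH2Cl2, rt
Reagents that add atoms: none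
Why: Proposed new method: cathodically regenerated divalent chromium (catalytic CrCl2, Me3SiCl releasing the metal from the trivalent chromium alkoxide, Al anode as electron source) inserts into the allylic C–Br bond by two one-electron steps, the allylchromium equilibrates to the isomer with C8 trans to CH2Cr and closes the ten-membered ring through a chair Zimmerman–Traxler transition state with C5 and C8 equatorial (6,7-anti, hence the trans-lactone), while the C8 silyloxy group lies antiperiplanar to the forming C6–C7 bond with H-8 turned toward the enal (the Felkin–Anh sense reported for Hiyama additions of δ-oxygenated allylic bromides), so the purchased C8 centre sets C7 and C6, slow addition gives pseudo-high dilution and the potential is held at the chromium couple so that enal, benzoate and bromide are not reduced directly; the closest known reaction types are the stoichiometric CrCl2 Nozaki–Hiyama–Kishi-type Barbier macrocyclisation of 2-(bromomethyl)enoate aldehydes to germacranolides and intermolecular chromium-catalysed electroreductive additions of organic halides to aldehydes, neither shown for a catalytic electrochemical 2-(alkoxycarbonyl)allyl ring closure.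

Step 15
Reactants: 26 (3S,6R,7S,8R)-3-(benzoyloxy)-8-(TBS-oxy)germacra-1(10)E,4Z,11(13)-trien-12,6-olide
Product: 27 (3S,6R,7R,8R)-3-(benzoyloxy)-8-hydroxygermacra-1(10)E,4Z,11(13)-trien-12,6-olide
Conditions: HF·pyridine, pyridine, THF, 0 °C → rt
Reagents that add atoms: none
Why: Non-basic fluoride desilylation frees the C8-OH and leaves the α-methylene lactone and the benzoate intact.

Step 16
Reactants: 28 (S)-lactic acid
Product: 29 (2S,5S)-2-tert-butyl-5-methyl-1,3-dioxolan-4-one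
Conditions: t-BuCHO, p-TsOH·H2O (cat.), H2SO4 (cat.), pentane, reflux (Dean–Stark); recrystallisation (cis isomer)
Reagents that add atoms: pivalaldehyde, CC(C)(C)C=O
Why: Seebach acetalisation; the lactate centre induces the cis acetal centre, which stores the chirality for the enolate step (self-regeneration of stereocentres).

Step 17
Reactants: 29 (2S,5S)-2-tert-butyl-5-methyl-1,3-dioxolan-4-one
Product: 32 (1R)-1-[(2S,4R)-2-tert-butyl-4-methyl-5-oxo-1,3-dioxolan-4-yl]ethyl methanesulfonate, via lithium enolate 30 (not isolated), via lithium aldolate 31 (not isolated)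
Conditions: LiN(i-Pr)2, THF, −78 °C; CH3CHO, −78 °C; MsCl, −78 → 0 °C
Reagents that add atoms: acetaldehyde, CC=O; methanesulfonyl chloride, CS(=O)(=O)Cl
Why: Aldol addition of the dioxolanone enolate anti to the tert-butyl group sets the quaternary centre with net retention, a chair Zimmerman–Traxler transition state with the acetaldehyde methyl equatorial sets the carbinol centre (minor epimer removed by chromatography), and the aldolate is mesylated in situ.

Step 18
Reactants: 32 (1R)-1-[(2S,4R)-2-tert-butyl-4-methyl-5-oxo-1,3-dioxolan-4-yl]ethyl methanesulfonate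
Product: 35 (2R,3S)-2,3-dimethyloxirane-2-carboxylic acid, via potassium hydroxy mesylate carboxylate 33 (not isolated), via potassium glycidate 34 (not isolated)
Conditions: KOH (3.5 equiv), MeOH/H2O, 0 °C → rt; then aq. KHSO4 to pH 3, 0 °C, EtOAc extraction
Reagents that add atoms: potassium hydroxide, [K+].[OH-]
Why: Saponification releases pivalaldehyde and the tertiary alkoxide, which displaces the mesylate intramolecularly with inversion (Williamson-type epoxide closure) to give the cis-dimethyl glycidic acid.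

Step 19
Reactants: 27 (3S,6R,7R,8R)-3-(benzoyloxy)-8-hydroxygermacra-1(10)E,4Z,11(13)-trien-12,6-olide; 35 (2R,3S)-2,3-dimethyloxirane-2-carboxylic acid
Product: 37 (3S,6R,7R,8R)-3-(benzoyloxy)-8-{[(2R,3S)-2,3-dimethyloxiran-2-yl]carbonyloxy}germacra-1(10)E,4Z,11(13)-trien-12,6-olide, via mixed anhydride 36 (not isolated)
Conditions: 2,4,6-Cl3C6H2COCl, Et3N, toluene, rt; then 27, DMAP, rt
Reagents that add atoms: none
Why: Yamaguchi esterification through the mixed anhydride acylates the hindered secondary C8-OH under basic conditions that spare the acid-sensitive glycidate and touch no stereocentre.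

Step 20
Reactants: 37 (3S,6R,7R,8R)-3-(benzoyloxy)-8-{[(2R,3S)-2,3-dimethyloxiran-2-yl]carbonyloxy}germacra-1(10)E,4Z,11(13)-trien-12,6-olide
Product: 38 (1R,3S,6R,7R,8R,10R)-3-(benzoyloxy)-1,10-epoxy-8-{[(2R,3S)-2,3-dimethyloxiran-2-yl]carbonyloxy}germacra-4Z,11(13)-dien-12,6-olide (CNP0324463.5)
Conditions: m-CPBA (1.1 equiv), NaHCO3, CH2Cl2, 0 °C
Reagents that add atoms: 3-chloroperoxybenzoic acid, O=C(OO)c1cccc(Cl)c1
Why: Prilezhaev epoxidation attacks only the electron-rich E-1(10) alkene (the 4,5-alkene is deactivated by two allylic acyloxy groups, the methylene lactone is electron-poor) from its exposed outer face in the ring conformation fixed by C3, C6, C7 and C8, which should give the 1R,10R trans-oxirane, the buffer preventing transannular opening.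

## Compound list

1 | (S)-glycidol | C1[C@@H](O1)CO | starting material
2 | (R)-pent-4-yne-1,2-diol | C#CC[C@@H](O)CO | intermediate
3 | (R)-1-(TES-oxy)pent-4-yn-2-ol | C#CC[C@@H](O)CO[Si](CC)(CC)CC | intermediate
4 | (R)-2-(TBS-oxy)-1-(TES-oxy)pent-4-yne | C#CC[C@@H](O[Si](C)(C)C(C)(C)C)CO[Si](CC)(CC)CC | intermediate
5 | dimethyl[(1E,4R)-4-(TBS-oxy)-2-methyl-5-(TES-oxy)pent-1-enyl]alane | C[Al](C)/C=C(\C)C[C@@H](O[Si](C)(C)C(C)(C)C)CO[Si](CC)(CC)CC | intermediate
6 | (1E,4R)-4-(TBS-oxy)-1-iodo-2-methyl-5-(TES-oxy)pent-1-ene | I/C=C(\C)C[C@@H](O[Si](C)(C)C(C)(C)C)CO[Si](CC)(CC)CC | intermediate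
7 | methyl (S)-glycidate (methyl (S)-oxirane-2-carboxylate) | COC(=O)[C@@H]1CO1 | starting material
8 | [(1E,4R)-4-(TBS-oxy)-2-methyl-5-(TES-oxy)pent-1-enyl]lithium | [Li]/C=C(\C)C[C@@H](O[Si](C)(C)C(C)(C)C)CO[Si](CC)(CC)CC | intermediate
9 | [(1E,4R)-4-(TBS-oxy)-2-methyl-5-(TES-oxy)pent-1-enyl]magnesium bromide | Br[Mg]/C=C(\C)C[C@@H](O[Si](C)(C)C(C)(C)C)CO[Si](CC)(CC)CC | intermediate
10 | methyl (2S,4E,7R)-7-(TBS-oxy)-2-hydroxy-5-methyl-8-(TES-oxy)oct-4-enoate | COC(=O)[C@@H](O)C/C=C(\C)C[C@@H](O[Si](C)(C)C(C)(C)C)CO[Si](CC)(CC)CC | intermediate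
11 | (2S,4E,7R)-7-(TBS-oxy)-2-hydroxy-N-methoxy-N,5-dimethyl-8-(TES-oxy)oct-4-enamide | CON(C)C(=O)[C@@H](O)C/C=C(\C)C[C@@H](O[Si](C)(C)C(C)(C)C)CO[Si](CC)(CC)CC | intermediate
12 | (3S,5E,8R)-8-(TBS-oxy)-3-hydroxy-6-methyl-9-(TES-oxy)non-5-en-2-one | CC(=O)[C@@H](O)C/C=C(\C)C[C@@H](O[Si](C)(C)C(C)(C)C)CO[Si](CC)(CC)CC | intermediate
13 | (3S,5E,8R)-8-(TBS-oxy)-6-methyl-2-oxo-9-(TES-oxy)non-5-en-3-yl (triphenylphosphoranylidene)acetate | CC(=O)[C@@H](OC(=O)C=P(c1ccccc1)(c1ccccc1)c1ccccc1)C/C=C(\C)C[C@@H](O[Si](C)(C)C(C)(C)C)CO[Si](CC)(CC)CC | intermediate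
14 | (5S)-5-[(2E,5R)-5-(TBS-oxy)-3-methyl-6-(TES-oxy)hex-2-enyl]-4-methylfuran-2(5H)-one | O=C1C=C(C)[C@@H](O1)C/C=C(\C)C[C@@H](O[Si](C)(C)C(C)(C)C)CO[Si](CC)(CC)CC | intermediate
15 | (2Z,4S,6E,9R)-9-(TBS-oxy)-3,7-dimethyl-10-(TES-oxy)deca-2,6-diene-1,4-diol | OC/C=C(/C)[C@@H](O)C/C=C(\C)C[C@@H](O[Si](C)(C)C(C)(C)C)CO[Si](CC)(CC)CC | intermediate
16 | (2Z,4S,6E,9R)-1,9-bis(TBS-oxy)-3,7-dimethyl-10-(TES-oxy)deca-2,6-dien-4-ol | CC(C)(C)[Si](C)(C)OC/C=C(/C)[C@@H](O)C/C=C(\C)C[C@@H](O[Si](C)(C)C(C)(C)C)CO[Si](CC)(CC)CC | intermediate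
17 | (2Z,4S,6E,9R)-1,9-bis(TBS-oxy)-3,7-dimethyl-10-(TES-oxy)deca-2,6-dien-4-yl benzoate | CC(C)(C)[Si](C)(C)OC/C=C(/C)[C@@H](OC(=O)c1ccccc1)C/C=C(\C)C[C@@H](O[Si](C)(C)C(C)(C)C)CO[Si](CC)(CC)CC | intermediate
18 | {[(2R,4E,7S,8Z)-7-(benzoyloxy)-2,10-bis(TBS-oxy)-4,8-dimethyldeca-4,8-dienyl]oxy}dimethylsulfonium chloride | CC(C)(C)[Si](C)(C)OC/C=C(/C)[C@@H](OC(=O)c1ccccc1)C/C=C(\C)C[C@@H](O[Si](C)(C)C(C)(C)C)CO[S+](C)C.[Cl-] | intermediate
19 | (2Z,4S,6E,9R)-1,9-bis(TBS-oxy)-3,7-dimethyl-10-oxodeca-2,6-dien-4-yl benzoate | CC(C)(C)[Si](C)(C)OC/C=C(/C)[C@@H](OC(=O)c1ccccc1)C/C=C(\C)C[C@@H](O[Si](C)(C)C(C)(C)C)C=O | intermediate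
20 | methyl (4R,6E,9S,10Z)-9-(benzoyloxy)-4,12-bis(TBS-oxy)-3-hydroxy-6,10-dimethyl-2-methylidenedodeca-6,10-dienoate (both C3 epimers) | CC(C)(C)[Si](C)(C)OC/C=C(/C)[C@@H](OC(=O)c1ccccc1)C/C=C(\C)C[C@@H](O[Si](C)(C)C(C)(C)C)C(O)C(=C)C(=O)OC | intermediate
21 | methyl (2Z,4R,6E,9S,10Z)-9-(benzoyloxy)-2-(bromomethyl)-4,12-bis(TBS-oxy)-6,10-dimethyldodeca-2,6,10-trienoate | CC(C)(C)[Si](C)(C)OC/C=C(/C)[C@@H](OC(=O)c1ccccc1)C/C=C(\C)C[C@@H](O[Si](C)(C)C(C)(C)C)/C=C(\CBr)C(=O)OC | intermediate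
22 | methyl (2Z,4R,6E,9S,10Z)-9-(benzoyloxy)-2-(bromomethyl)-4-(TBS-oxy)-12-hydroxy-6,10-dimethyldodeca-2,6,10-trienoate | OC/C=C(/C)[C@@H](OC(=O)c1ccccc1)C/C=C(\C)C[C@@H](O[Si](C)(C)C(C)(C)C)/C=C(\CBr)C(=O)OC | intermediate
23 | methyl (2Z,4R,6E,9S,10Z)-9-(benzoyloxy)-2-(bromomethyl)-4-(TBS-oxy)-6,10-dimethyl-12-oxododeca-2,6,10-trienoate | O=C/C=C(/C)[C@@H](OC(=O)c1ccccc1)C/C=C(\C)C[C@@H](O[Si](C)(C)C(C)(C)C)/C=C(\CBr)C(=O)OC | intermediate
24 | methyl 2-[(1R,2R,3Z,5S,7E,10R)-5-(benzoyloxy)-10-(TBS-oxy)-4,8-dimethyl-2-(trimethylsilyloxy)cyclodeca-3,7-dien-1-yl]prop-2-enoate | C=C(C(=O)OC)[C@H]1[C@H](O[Si](C)(C)C)/C=C(/C)[C@@H](OC(=O)c2ccccc2)C/C=C(\C)C[C@H]1O[Si](C)(C)C(C)(C)C | intermediate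
25 | methyl 2-[(1S,2R,3Z,5S,7E,10R)-5-(benzoyloxy)-10-(TBS-oxy)-2-hydroxy-4,8-dimethylcyclodeca-3,7-dien-1-yl]prop-2-enoate | C=C(C(=O)OC)[C@H]1[C@H](O)/C=C(/C)[C@@H](OC(=O)c2ccccc2)C/C=C(\C)C[C@H]1O[Si](C)(C)C(C)(C)C | intermediate
26 | (3S,6R,7S,8R)-3-(benzoyloxy)-8-(TBS-oxy)germacra-1(10)E,4Z,11(13)-trien-12,6-olide | C=C1C(=O)O[C@@H]2/C=C(/C)[C@@H](OC(=O)c3ccccc3)C/C=C(\C)C[C@@H](O[Si](C)(C)C(C)(C)C)[C@@H]12 | intermediate
27 | (3S,6R,7R,8R)-3-(benzoyloxy)-8-hydroxygermacra-1(10)E,4Z,11(13)-trien-12,6-olide | C=C1C(=O)O[C@@H]2/C=C(/C)[C@@H](OC(=O)c3ccccc3)C/C=C(\C)C[C@@H](O)[C@@H]12 | intermediate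
28 | (S)-lactic acid | C[C@H](O)C(=O)O | starting material
29 | (2S,5S)-2-tert-butyl-5-methyl-1,3-dioxolan-4-one | C[C@@H]1O[C@H](C(C)(C)C)OC1=O | intermediate
30 | lithium (2S)-2-tert-butyl-5-methyl-1,3-dioxol-4-olate | [Li]OC1=C(C)O[C@H](C(C)(C)C)O1 | intermediate
31 | lithium (1R)-1-[(2S,4R)-2-tert-butyl-4-methyl-5-oxo-1,3-dioxolan-4-yl]ethanolate | C[C@]1([C@@H](C)O[Li])O[C@H](C(C)(C)C)OC1=O | intermediate
32 | (1R)-1-[(2S,4R)-2-tert-butyl-4-methyl-5-oxo-1,3-dioxolan-4-yl]ethyl methanesulfonate | C[C@]1([C@@H](C)OS(C)(=O)=O)O[C@H](C(C)(C)C)OC1=O | intermediate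
33 | potassium (2R,3R)-2-hydroxy-2-methyl-3-(methylsulfonyloxy)butanoate | C[C@@](O)([C@@H](C)OS(C)(=O)=O)C(=O)[O-].[K+] | intermediate
34 | potassium (2R,3S)-2,3-dimethyloxirane-2-carboxylate | [K+].[O-]C(=O)[C@]1(C)O[C@H]1C | intermediate
35 | (2R,3S)-2,3-dimethyloxirane-2-carboxylic acid | OC(=O)[C@]1(C)O[C@H]1C | intermediate
36 | (2R,3S)-2,3-dimethyloxirane-2-carboxylic 2,4,6-trichlorobenzoic anhydride | O=C(OC(=O)[C@]1(C)O[C@H]1C)c1c(Cl)cc(Cl)cc1Cl | intermediate
37 | (3S,6R,7R,8R)-3-(benzoyloxy)-8-{[(2R,3S)-2,3-dimethyloxiran-2-yl]carbonyloxy}germacra-1(10)E,4Z,11(13)-trien-12,6-olide | C=C1C(=O)O[C@@H]2/C=C(/C)[C@@H](OC(=O)c3ccccc3)C/C=C(\C)C[C@@H](OC(=O)[C@]3(C)O[C@H]3C)[C@@H]12 | intermediate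
38 | (1R,3S,6R,7R,8R,10R)-3-(benzoyloxy)-1,10-epoxy-8-{[(2R,3S)-2,3-dimethyloxiran-2-yl]carbonyloxy}germacra-4Z,11(13)-dien-12,6-olide (CNP0324463.5) | C=C1C(=O)O[C@@H]2/C=C(/C)[C@@H](OC(=O)c3ccccc3)C[C@H]3O[C@]3(C)C[C@@H](OC(=O)[C@]3(C)O[C@H]3C)[C@@H]12 | target

## Step count and risks

Total step count: 20. Longest linear sequence: 17 (steps 1–15, 19, 20); the side-chain acid takes 3 steps (16–18).

Steps most likely to fail:

Step 14 (the proposed electrochemical ring closure). The risks are direct cathodic reduction of the bromide or enal, oligomerisation, and an unproven 7,8-relay in the macrocyclic transition state. The fallback gives up electrocatalysis for the stoichiometric organochromium chemistry already used for ten-membered germacranolide rings. It sets out from enal bromide 23: Finkelstein exchange (NaI, acetone, 0 °C, dark) gives methyl (2Z,4R,6E,9S,10Z)-9-(benzoyloxy)-4-(TBS-oxy)-2-(iodomethyl)-6,10-dimethyl-12-oxododeca-2,6,10-trienoate F2. F2 is added over 10 h to excess CrCl2 (10 equiv) in degassed DMF/THF at rt (2 mM), a thermal Nozaki–Hiyama Barbier macrocyclisation through the same chair transition state. Acidic work-up (HCl, then p-TsOH) lactonises the hydroxy ester, and the fallback comes back to the route at lactone 26.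

Step 10 (Baylis–Hillman reaction of the α-silyloxy aldehyde). The reaction is slow and DABCO may epimerise C8. The fallback replaces amine catalysis by a preformed, non-basic acrylate α-anion equivalent. It sets out from aldehyde 19: hydroalumination of methyl propiolate with i-Bu2AlH and N-methylmorpholine N-oxide (THF, 0 °C) gives diisobutyl[1-(methoxycarbonyl)ethenyl]alane F1, which adds to 19 at −78 → 0 °C (the benzoate is not attacked). Rochelle-salt work-up gives the same hydroxy ester, and the fallback comes back at 20.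

Step 20 (site and face selectivity of the last epoxidation; acid-triggered transannular opening). The fallback moves the epoxidation before the acylation and lets the free alcohol deliver the oxidant. It sets out from hydroxy lactone 27: VO(acac)2 (5 mol%), t-BuOOH, 2,6-lutidine, CH2Cl2, 0 °C; the homoallylic 8-OH directs the oxidant to the 1(10)-alkene only and from the side it occupies, giving (1R,3S,6R,7R,8R,10R)-3-(benzoyloxy)-1,10-epoxy-8-hydroxygermacra-4Z,11(13)-dien-12,6-olide F3. Yamaguchi acylation of F3 with acid 35 (through anhydride 36, Et3N, DMAP, toluene) comes back at target 38.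

## Further compounds

F1 | step 10 | diisobutyl[1-(methoxycarbonyl)ethenyl]alane | C=C(C(=O)OC)[Al](CC(C)C)CC(C)C
F2 | step 14 | methyl (2Z,4R,6E,9S,10Z)-9-(benzoyloxy)-4-(TBS-oxy)-2-(iodomethyl)-6,10-dimethyl-12-oxododeca-2,6,10-trienoate | O=C/C=C(/C)[C@@H](OC(=O)c1ccccc1)C/C=C(\C)C[C@@H](O[Si](C)(C)C(C)(C)C)/C=C(\CI)C(=O)OC
F3 | step 20 | (1R,3S,6R,7R,8R,10R)-3-(benzoyloxy)-1,10-epoxy-8-hydroxygermacra-4Z,11(13)-dien-12,6-olide | C=C1C(=O)O[C@@H]2/C=C(/C)[C@@H](OC(=O)c3ccccc3)C[C@H]3O[C@]3(C)C[C@@H](O)[C@@H]12
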